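## Retrosynthetic overview

1. Feature: ring A (C4a, C5, C6, C7, C8, C8a) carries oxygen on C5, C7 and C8a and the C4 acyl carbon on C4a. This is the pattern of a triketide ester folded by C-acylation, and its only methylated oxygen (O7) coincides with the enol ether of a 4-methoxy-2-pyranone.
2. Ring B (O1–C2): the chromone comes from a silyl-protected 2,6-dihydroxy-4-methoxyphenyl 1,3-diketone whose two phenols are equivalent.
3. Ring A (C4a–C8a): the aryl diketone comes from its isomer, a 6-(2,4-dioxoalkyl)-4-methoxy-2-pyranone, in which the lactone carbonyl is C8a and the CH2 on pyranone C6 is C4a.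
4. C2–C3: the pyranonyl diketone comes from the dianion of 4-methoxy-6-(2-oxopropyl)-2-pyranone and the imidazolide of a (3R)-3-silyloxy acid. The stereocentre is set by Noyori hydrogenation of the β-keto ester built from Meldrum's acid and methyl 6-chloro-6-oxohexanoate.
5. Ring order: 2-pyranone (purchased), then ring A at its expense (step 9), then ring B (step 10).

Key step: step 9

Remark: chromone numbering (O1, C2, C3, C4, C4a, C5 to C8, C8a) is used for the ring atoms in all intermediates. CIP analysis of the given SMILES gives (R) at the carbinol carbon. In every intermediate the CH2 leading to the carbonyl or chromone side outranks the (CH2)4 chain, so the descriptor stays (R) throughout.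

## Route

Step 1
Reactants: 1 Meldrum's acid (2,2-dimethyl-1,3-dioxane-4,6-dione); 2 methyl 6-chloro-6-oxohexanoate
Product: 3 methyl 6-(2,2-dimethyl-4,6-dioxo-1,3-dioxan-5-ylidene)-6-hydroxyhexanoate (enol form of the 5-acyl Meldrum's acid)
Conditions: pyridine (2.2 equiv), CH2Cl2, 0 °C → rt; 1 M aq HCl wash
Reagents that add atoms: none
Why: C-acylation of the strongly acidic C5 methylene of Meldrum's acid by an acid chloride with pyridine as base is the standard route to 5-acyl Meldrum's acids, and the remote methyl ester takes no part.

Step 2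
Reactants: 3 methyl 6-(2,2-dimethyl-4,6-dioxo-1,3-dioxan-5-ylidene)-6-hydroxyhexanoate
Product: 5 1-benzyl 8-methyl 3-oxooctanedioate, via acylketene 4 (not isolated)
Conditions: BnOH (1.1 equiv), toluene, 110 °C
Reagents that add atoms: benzyl alcohol, OCc1ccccc1
Why: On heating, the acyl Meldrum's acid undergoes cycloreversion to acetone, carbon dioxide and acylketene 4, which benzyl alcohol traps as the β-keto ester (acyl Meldrum's acid alcoholysis), so that the two ester termini become chemically distinct.

Step 3
Reactants: 5 1-benzyl 8-methyl 3-oxooctanedioate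
Product: 6 1-benzyl 8-methyl (3R)-3-hydroxyoctanedioate
Conditions: H2 (100 bar), RuBr2[(R)-BINAP] (1 mol %), CH2Cl2, 40 °C
Reagents that add atoms: none
Why: Noyori asymmetric hydrogenation, in which the β-keto ester binds ruthenium through both carbonyl oxygens and the (R)-BINAP ligand directs hydride to the ketone face that gives the (3R)-alcohol, the same sense as in the reduction of methyl acetoacetate to methyl (R)-3-hydroxybutanoate, while the aprotic solvent rules out ester exchange and the homogeneous catalyst leaves the benzyl ester intact.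

Step 4
Reactants: 6 1-benzyl 8-methyl (3R)-3-hydroxyoctanedioate
Product: 7 1-benzyl 8-methyl (3R)-3-[(tert-butyldimethylsilyl)oxy]octanedioate
Conditions: TBSCl (1.3 equiv), imidazole (2.5 equiv), DMF, rt
Reagents that add atoms: tert-butyldimethylsilyl chloride, CC(C)(C)[Si](C)(C)Cl
Why: Standard silylation of a secondary alcohol with TBSCl and imidazole is mild enough not to trigger β-elimination of the hydroxy ester and does not touch the C3 configuration.

Step 5
Reactants: 7 1-benzyl 8-methyl (3R)-3-[(tert-butyldimethylsilyl)oxy]octanedioate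
Product: 8 (3R)-3-[(tert-butyldimethylsilyl)oxy]-8-methoxy-8-oxooctanoic acid
Conditions: H2 (1 bar), Pd/C (10 wt %), EtOAc, rt
Reagents that add atoms: none
Why: Hydrogenolysis of the benzylic C–O bond over palladium frees only the C1 acid, since the methyl ester and the silyl ether are inert to hydrogen in a neutral aprotic solvent.

Step 6
Reactants: 8 (3R)-3-[(tert-butyldimethylsilyl)oxy]-8-methoxy-8-oxooctanoic acid
Product: 9 methyl (6R)-6-[(tert-butyldimethylsilyl)oxy]-8-(1H-imidazol-1-yl)-8-oxooctanoate
Conditions: 1,1'-carbonyldiimidazole (1.1 equiv), CH2Cl2, rt; brief wash with ice-cold water, dry (Na2SO4), concentrate, use at once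
Reagents that add atoms: 1,1'-carbonyldiimidazole, O=C(n1ccnc1)n1ccnc1
Why: Activation of the carboxylic acid as its N-acylimidazole proceeds under neutral conditions driven by loss of carbon dioxide, and the cold aqueous wash removes imidazole and surplus reagent, both of which would otherwise consume the dianion in step 8.

Step 7
Reactants: 10 4-methoxy-6-methyl-2H-pyran-2-one
Product: 12 4-methoxy-6-(2-oxopropyl)-2H-pyran-2-one, via lithiated pyranone 11 (not isolated)
Conditions: 10 (2.0 equiv), LiN(i-Pr)2 (2.0 equiv), THF, −78 °C; MeC(O)N(OMe)Me (1.0 equiv), −78 → −40 °C; AcOH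
Reagents that add atoms: N-methoxy-N-methylacetamide, CC(=O)N(C)OC
Why: Kinetic deprotonation of the pyranone occurs at the C6 methyl group to give the vinylogous ester enolate 11, which is acylated by the N-methoxy-N-methylamide (Weinreb ketone synthesis) to form the C4–C4a bond, the second equivalent of 11 serving as base for the more acidic product.

Step 8
Reactants: 12 4-methoxy-6-(2-oxopropyl)-2H-pyran-2-one; 9 methyl (6R)-6-[(tert-butyldimethylsilyl)oxy]-8-(1H-imidazol-1-yl)-8-oxooctanoate
Product: 14 methyl (6R)-6-[(tert-butyldimethylsilyl)oxy]-11-(4-methoxy-2-oxo-2H-pyran-6-yl)-8,10-dioxoundecanoate, via dilithio dianion 13 (not isolated)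
Conditions: 12 (2.1 equiv), LiN(i-Pr)2 (4.3 equiv), THF, −78 → −20 °C; 9 (1.0 equiv), THF, −78 °C; AcOH
Reagents that add atoms: none
Why: γ-Acylation of a 1,3-dicarbonyl-type dianion (crossed Claisen condensation), in which the terminal, less stabilised carbanion of 13 is the more nucleophilic site and attacks the acylimidazole, at −78 °C far more electrophilic than the methyl ester, while the second equivalent of 13 deprotonates the new 1,3-diketone and the stereocentre is not involved.

Step 9
Reactants: 14 methyl (6R)-6-[(tert-butyldimethylsilyl)oxy]-11-(4-methoxy-2-oxo-2H-pyran-6-yl)-8,10-dioxoundecanoate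
Product: 16 methyl (6R)-6-[(tert-butyldimethylsilyl)oxy]-10-(2,6-dihydroxy-4-methoxyphenyl)-8,10-dioxodecanoate, via ring-opened enoate 15 (not isolated)
Conditions: Mg(OMe)2 (8 equiv, solution in MeOH), MeOH, reflux, Ar; cold 1 M aq HCl
Reagents that add atoms: none
Why: Methoxide from Mg(OMe)2 adds reversibly to the lactone carbonyl and breaks the O1–C2 bond of the 2-pyranone, which gives the acyclic enoate 15 as a magnesium polyenolate; its new methyl ester and the rest of the carbon chain stay cis on the double bond as they were in the ring, a geometry that carries the descriptor (E) because OMe outranks CH2. The methylene that joined the pyranone to the side chain (future C4a) now lies between two ketones (future C5 and C4), and its magnesium-bridged enolate attacks the ester carbonyl (future C8a), expels methoxide and the resulting cyclohexenedione tautomerises to the phenol, so that the C4a–C8a bond and ring A arise in a net isomerisation driven by aromatisation. The closest known reaction type is the Mg(OMe)2-mediated opening and Claisen (Dieckmann-type) recyclisation of 6-(2-oxoalkyl)-2-pyranones and of 3,5,7-triketo esters to acylphloroglucinols. Ring A closes in the 6-(enolendo)-exo-trig mode, which is favoured for enolates, and no stereocentre is formed, the silyloxy-bearing carbon being a spectator. The selectivity needed is C-acylation at C4a in preference to the other six-ring foldings (aldol C8 to C4, aldol C6 to C2, addition–elimination C3 to C7) and to E1cB loss of the silyloxy group. The O7 methyl enol ether leaves C8 as a non-acidic sp2 CH and C7 as a poorly electrophilic vinylogous carbonate carbon, and magnesium holds the C2/C4 diketone as a chelated enolate whose carbonyl groups are poor electrophiles and whose negative charge opposes deprotonation of the CH2 next to the silyloxy carbon.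

Step 10
Reactants: 16 methyl (6R)-6-[(tert-butyldimethylsilyl)oxy]-10-(2,6-dihydroxy-4-methoxyphenyl)-8,10-dioxodecanoate
Product: 18 penithochromone O [methyl (6R)-6-hydroxy-7-(5-hydroxy-7-methoxy-4-oxo-4H-chromen-2-yl)heptanoate], via silylated chromone 17 (not isolated)
Conditions: HCl (1.25 M in MeOH), 0 °C → rt
Reagents that add atoms: none
Why: Acid-catalysed cyclodehydration of an o-hydroxyaryl 1,3-diketone, the closing stage of the Baker–Venkataraman chromone synthesis, in which one of the two equivalent phenols adds to the alkyl ketone C2 (6-exo-trig), the hemiketal loses water to give ring B in 17, and the same methanolic acid then solvolyses the secondary silyl ether without breaking the carbinol C–O bond, so that the (R) configuration is kept.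

## Compound list

1 | Meldrum's acid (2,2-dimethyl-1,3-dioxane-4,6-dione) | CC1(C)OC(=O)CC(=O)O1 | starting material
2 | methyl 6-chloro-6-oxohexanoate | COC(=O)CCCCC(Cl)=O | starting material
3 | methyl 6-(2,2-dimethyl-4,6-dioxo-1,3-dioxan-5-ylidene)-6-hydroxyhexanoate | COC(=O)CCCCC(O)=C1C(=O)OC(C)(C)OC1=O | intermediate
4 | methyl 6,8-dioxooct-7-enoate (acylketene, formed in the flask) | COC(=O)CCCCC(=O)C=C=O | intermediate
5 | 1-benzyl 8-methyl 3-oxooctanedioate | COC(=O)CCCCC(=O)CC(=O)OCc1ccccc1 | intermediate
6 | 1-benzyl 8-methyl (3R)-3-hydroxyoctanedioate | COC(=O)CCCC[C@@H](O)CC(=O)OCc1ccccc1 | intermediate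
7 | 1-benzyl 8-methyl (3R)-3-[(tert-butyldimethylsilyl)oxy]octanedioate | COC(=O)CCCC[C@@H](O[Si](C)(C)C(C)(C)C)CC(=O)OCc1ccccc1 | intermediate
8 | (3R)-3-[(tert-butyldimethylsilyl)oxy]-8-methoxy-8-oxooctanoic acid | COC(=O)CCCC[C@@H](O[Si](C)(C)C(C)(C)C)CC(=O)O | intermediate
9 | methyl (6R)-6-[(tert-butyldimethylsilyl)oxy]-8-(1H-imidazol-1-yl)-8-oxooctanoate | COC(=O)CCCC[C@@H](O[Si](C)(C)C(C)(C)C)CC(=O)n1ccnc1 | intermediate
10 | 4-methoxy-6-methyl-2H-pyran-2-one | COc1cc(C)oc(=O)c1 | starting material
11 | lithium 4-methoxy-6-methylidene-6H-pyran-2-olate (lithiated pyranone, formed in the flask) | [Li+].C=C1C=C(OC)C=C([O-])O1 | intermediate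
12 | 4-methoxy-6-(2-oxopropyl)-2H-pyran-2-one | CC(=O)Cc1cc(OC)cc(=O)o1 | intermediate
13 | dilithium bis-enolate of 12 (dianion at the ring-side CH2 and the terminal CH3, formed in the flask) | [Li+].[Li+].C=C([O-])C=C1C=C(OC)C=C([O-])O1 | intermediate
14 | methyl (6R)-6-[(tert-butyldimethylsilyl)oxy]-11-(4-methoxy-2-oxo-2H-pyran-6-yl)-8,10-dioxoundecanoate | COC(=O)CCCC[C@@H](O[Si](C)(C)C(C)(C)C)CC(=O)CC(=O)Cc1cc(OC)cc(=O)o1 | intermediate
15 | dimethyl (2E,11R)-11-[(tert-butyldimethylsilyl)oxy]-3-methoxy-5,7,9-trioxohexadec-2-enedioate (present as its magnesium polyenolate, formed in the flask) | COC(=O)CCCC[C@@H](O[Si](C)(C)C(C)(C)C)CC(=O)CC(=O)CC(=O)C/C(OC)=C\C(=O)OC | intermediate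
16 | methyl (6R)-6-[(tert-butyldimethylsilyl)oxy]-10-(2,6-dihydroxy-4-methoxyphenyl)-8,10-dioxodecanoate | COC(=O)CCCC[C@@H](O[Si](C)(C)C(C)(C)C)CC(=O)CC(=O)c1c(O)cc(OC)cc1O | intermediate
17 | methyl (6R)-6-[(tert-butyldimethylsilyl)oxy]-7-(5-hydroxy-7-methoxy-4-oxo-4H-chromen-2-yl)heptanoate (formed in the flask) | COC(=O)CCCC[C@@H](O[Si](C)(C)C(C)(C)C)Cc1cc(=O)c2c(O)cc(OC)cc2o1 | intermediate
18 | penithochromone O, methyl (6R)-6-hydroxy-7-(5-hydroxy-7-methoxy-4-oxo-4H-chromen-2-yl)heptanoate | COC(=O)CCCC[C@@H](O)Cc1cc(=O)c2c(O)cc(OC)cc2o1 | target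

## Step count and risks

Total step count: 10. Longest linear sequence: 9 steps (steps 1 to 6, then 8, 9 and 10). Step 7 is a one-step side branch.

**Step 9 (most at risk).**
- The reversible lactone opening may stall.
- The polyenolate may fold by an aldol mode onto a side-chain ketone instead of by C-acylation.
- Methoxide may cleave the 1,3-diketone by a retro-Claisen process.
- The silyloxy group may be lost by E1cB elimination on prolonged heating.

In the fallback, ring A is taken from the aromatic pool instead of being folded. Commercial 1-(2,6-dihydroxy-4-methoxyphenyl)ethanone F1 is treated with LiN(SiMe3)2 (about 4 equiv, THF, −78 → −10 °C). This gives trilithium 1-(4-methoxy-2,6-dioxidophenyl)ethen-1-olate F2. Its enolate carbon is C-acylated by the imidazolide at −78 °C and the mixture is quenched with AcOH, the direct polyanion variant of the Baker–Venkataraman synthesis of o-hydroxyaryl 1,3-diketones. This fallback sets out from 9 and comes back to the route at 16.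

**Step 8.**
- The strongly basic dianion may take a proton from the α-CH2 of the imidazolide, with subsequent loss of silanolate.
- Acylation may occur on oxygen.
- The second deprotonation of 12 may remain incomplete.

In the fallback, the C2–C3 bond is made by aldol addition and the oxidation level is adjusted afterwards.
- BH3·SMe2 (THF, 0 °C → rt) reduces the acid chemoselectively to methyl (6R)-6-[(tert-butyldimethylsilyl)oxy]-8-hydroxyoctanoate F3.
- IBX (2-iodoxybenzoic acid, EtOAc, reflux) oxidises it to methyl (6R)-6-[(tert-butyldimethylsilyl)oxy]-8-oxooctanoate F4.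
- Dianion 13 (1.1 equiv, THF, −78 °C) adds to the aldehyde. The aldolate formed is not acidic and needs no sacrificial equivalent. The product is methyl (6R)-6-[(tert-butyldimethylsilyl)oxy]-8-hydroxy-11-(4-methoxy-2-oxo-2H-pyran-6-yl)-10-oxoundecanoate F5, as both C8 epimers.
- IBX in hot EtOAc converts the β-hydroxy ketone to the 1,3-diketone, which removes the extra stereocentre.

This fallback sets out from 8 (with 13 made from 12 as before) and comes back at 14.

**Step 7.**
- Acyl transfer to the stabilised and thermally fragile anion may be slow.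
- Ring lithiation at C3 may compete.
- The anion may self-condense on warming.

In the fallback, the more reactive aldehyde electrophile is used. Anion 11 (LiN(i-Pr)2, 1.05 equiv, THF, −78 °C) adds to acetaldehyde to give racemic 6-(2-hydroxypropyl)-4-methoxy-2H-pyran-2-one F6, which IBX (EtOAc, reflux) oxidises to the ketone. This fallback sets out from 10 and comes back at 12.

## Further compounds

F1 | step 9 | 1-(2,6-dihydroxy-4-methoxyphenyl)ethanone (purchased) | CC(=O)c1c(O)cc(OC)cc1O
F2 | step 9 | trilithium 1-(4-methoxy-2,6-dioxidophenyl)ethen-1-olate | [Li+].[Li+].[Li+].C=C([O-])c1c([O-])cc(OC)cc1[O-]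
F3 | step 8 | methyl (6R)-6-[(tert-butyldimethylsilyl)oxy]-8-hydroxyoctanoate | COC(=O)CCCC[C@@H](O[Si](C)(C)C(C)(C)C)CCO
F4 | step 8 | methyl (6R)-6-[(tert-butyldimethylsilyl)oxy]-8-oxooctanoate | COC(=O)CCCC[C@@H](O[Si](C)(C)C(C)(C)C)CC=O
F5 | step 8 | methyl (6R)-6-[(tert-butyldimethylsilyl)oxy]-8-hydroxy-11-(4-methoxy-2-oxo-2H-pyran-6-yl)-10-oxoundecanoate (both C8 epimers) | COC(=O)CCCC[C@@H](O[Si](C)(C)C(C)(C)C)CC(O)CC(=O)Cc1cc(OC)cc(=O)o1
F6 | step 7 | 6-(2-hydroxypropyl)-4-methoxy-2H-pyran-2-one (racemic) | CC(O)Cc1cc(OC)cc(=O)o1
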